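**Plan**

Numbering: arene C1 carries the 3-(benzoyloxy)prop-1-en-2-yl arm, C3 the free OH, C4 the methyl and C6 the isobutyryloxy group. The two para oxygens O3 and O6 carry different substituents, and this maps them onto the ketene carbon (C3) and the protected carbinol carbon (C6) of a 4-alkenyl-4-silyloxycyclobutenone; that feature makes the key step possible.
Retrosynthesis: cut the two ester C–O bonds (O6–isobutyryl, allylic O–benzoyl), then the arene C3–C4 bond back to cyclobutenone 12, then the C1–arm bond and the C6–propenyl bond back to isopropyl semisquarate and diisopropyl squarate.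
Forward: squarate to semisquarate; (E)-propenyllithium adds at the future C6 and the carbinol is silylated; the 2-lithioallyl silyl ether adds and the carbonyl is transposed (future C1 arm); heating expands the four-membered ring to the benzene ring, the only ring formed.
Endgame: O3 is masked as a tetrahydropyranyl acetal, both silyl groups are removed, the phenoxide O6 is isobutyrylated, the allylic alcohol is benzoylated and the acetal is hydrolysed.
Stereochemistry: the target is achiral; the (E)-propenyl geometry comes from (E)-1-bromoprop-1-ene and is erased on aromatization, and the only selectivity needed is the torquoselectivity of the ring opening.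

Key step: step 6

Remark: every chiral intermediate (6, 7, 11, 12, 14, 16, 17, 19, 21) is a racemate; 11 is a diastereomer mixture that converges within its own step.

**Route**

Step 1
Reactants: 1 diisopropyl squarate
Product: 3 3-isopropoxycyclobut-3-ene-1,2-dione (isopropyl semisquarate), via hydroxycyclobutenone 2 (not isolated)
Conditions: LiAlH(OtBu)3 (1.0 equiv), THF, −78 to 0 °C; dilute aq. HCl work-up; then conc. HCl (cat.), CH2Cl2, rt
Reagents that add atoms: water, O (oxygen of the new carbonyl)
Why: The hindered hydride adds once to a squarate carbonyl (1,2-reduction), and acid then ionizes the allylic hydroxyl with help from the vinylogous isopropoxy group, so that hydrolysis of the resulting oxocarbenium ion expels isopropanol and leaves the vinylic C–H (acid-mediated allylic transposition of a 4-hydroxycyclobutenone to a cyclobutenedione).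

Step 2
Reactants: 3 isopropyl semisquarate; 4 (E)-1-bromoprop-1-ene
Product: 6 4-hydroxy-3-isopropoxy-4-[(E)-prop-1-enyl]cyclobut-2-en-1-one (racemic), via (E)-prop-1-enyllithium 5 (not isolated)
Conditions: 4, t-BuLi (2.0 equiv), Et2O, −78 °C; then 3, THF, −78 °C; aq. NH4Cl
Reagents that add atoms: none
Why: Bromine–lithium exchange retains the (E)-geometry, and the vinyllithium should add 1,2 to the ketone carbonyl next to the isopropoxy-bearing carbon, which is more electrophilic than the vinylogous ester carbonyl (organolithium 1,2-addition to an alkoxycyclobutenedione); the carbinol centre forms as a racemate.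

Step 3
Reactants: 6 4-hydroxy-3-isopropoxy-4-[(E)-prop-1-enyl]cyclobut-2-en-1-one
Product: 7 4-(tert-butyldimethylsilyloxy)-3-isopropoxy-4-[(E)-prop-1-enyl]cyclobut-2-en-1-one (racemic)
Conditions: TBSOTf, 2,6-lutidine, CH2Cl2, −78 to 0 °C
Reagents that add atoms: tert-butyldimethylsilyl trifluoromethanesulfonate (TBSOTf), CC(C)(C)[Si](C)(C)OS(=O)(=O)C(F)(F)F
Why: A silyl triflate with a hindered pyridine base silylates hindered tertiary alcohols (silyl ether formation), and the ether both protects the carbinol from the next organolithium and later keeps O6 distinct from O3.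

Step 4
Reactants: 8 2-bromoprop-2-en-1-ol
Product: 9 [(2-bromoprop-2-en-1-yl)oxy](tert-butyl)dimethylsilane
Conditions: TBSCl, imidazole, CH2Cl2, 0 °C to rt
Reagents that add atoms: tert-butyldimethylsilyl chloride (TBSCl), CC(C)(C)[Si](C)(C)Cl
Why: Imidazole-promoted silylation of a primary alcohol is routine (silyl ether formation) and removes the acidic proton before halogen–lithium exchange.

Step 5
Reactants: 7 4-(tert-butyldimethylsilyloxy)-3-isopropoxy-4-[(E)-prop-1-enyl]cyclobut-2-en-1-one; 9 [(2-bromoprop-2-en-1-yl)oxy](tert-butyl)dimethylsilane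
Product: 12 4-(tert-butyldimethylsilyloxy)-3-[3-(tert-butyldimethylsilyloxy)prop-1-en-2-yl]-4-[(E)-prop-1-enyl]cyclobut-2-en-1-one (racemic), via vinyllithium 10 (not isolated), via lithium cyclobutenolate 11 (not isolated)
Conditions: 9, t-BuLi (2.0 equiv), Et2O, −78 °C; then 7, THF, −78 °C; then (CF3CO)2O, −78 °C; aq. NaHCO3
Reagents that add atoms: water, O (oxygen of the new carbonyl)
Why: The 2-lithioallyl ether adds to the vinylogous ester carbonyl, trifluoroacetylation of the tertiary alkoxide ionizes it to an isopropoxy-stabilized cyclobutenyl cation, and hydrolysis on work-up gives the transposed enone (Stork–Danheiser-type alkylative carbonyl transposition); because the silyloxy carbon is bonded to both ends of the enone, 1,2-addition/transposition and direct addition–elimination converge on the same product.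

Step 6
Reactants: 12 4-(tert-butyldimethylsilyloxy)-3-[3-(tert-butyldimethylsilyloxy)prop-1-en-2-yl]-4-[(E)-prop-1-enyl]cyclobut-2-en-1-one
Product: 15 4-(tert-butyldimethylsilyloxy)-5-[3-(tert-butyldimethylsilyloxy)prop-1-en-2-yl]-2-methylphenol, via dienylketene 13 (not isolated), via cyclohexadienone 14 (not isolated)
Conditions: toluene (degassed, 0.02 M), 110 °C
Reagents that add atoms: none
Why: Heating opens the cyclobutenone by a conrotatory 4π electrocyclic cleavage of the bond between the carbonyl carbon and the carbinol carbon to give dienylketene 13, whose ketene carbon (future C3) bonds to the propenyl terminus (future C4) in a disrotatory 6π electrocyclization to cyclohexadienone 14, and enolization of 14 delivers phenol 15. This is the Moore rearrangement, and the closest known reaction type is the thermal ring expansion of 4-alkenyl-4-hydroxy- and 4-alkenyl-4-silyloxycyclobutenones to hydroquinones and their monoethers. The only ring formed, the benzene ring, closes by thermal 6π electrocyclization of the ketene–diene triene (bond C3–C4), followed by tautomerization. No stereocentre survives, because the sp3 carbon of 14 is erased on aromatization. The step needs torquoselectivity in the ring opening, and the electron-donating silyloxy group secures it by rotating outward, which turns the propenyl group inward, cis to the ketene and away from the 2-substituted vinyl arm, while the (E)-geometry leaves only hydrogen on the inside of the closing terminus. Regiochemistry is fixed by the connectivity of 12 alone: H ends at C2, the side arm at C1, methyl at C4, the ketene oxygen as free O3–H and the carbinol oxygen as silylated O6.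

Step 7
Reactants: 15 4-(tert-butyldimethylsilyloxy)-5-[3-(tert-butyldimethylsilyloxy)prop-1-en-2-yl]-2-methylphenol
Product: 16 2-{4-(tert-butyldimethylsilyloxy)-5-[3-(tert-butyldimethylsilyloxy)prop-1-en-2-yl]-2-methylphenoxy}tetrahydro-2H-pyran (racemic)
Conditions: 3,4-dihydro-2H-pyran, PPTS (cat.), CH2Cl2, rt
Reagents that add atoms: 3,4-dihydro-2H-pyran, C1=COCCC1
Why: Acid-catalysed addition of the phenol to the enol ether (tetrahydropyranyl acetal formation) masks O3 under conditions that leave both silyl ethers and the alkene untouched; the acetal carbon forms as a racemate.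

Step 8
Reactants: 16 2-{4-(tert-butyldimethylsilyloxy)-5-[3-(tert-butyldimethylsilyloxy)prop-1-en-2-yl]-2-methylphenoxy}tetrahydro-2H-pyran
Product: 17 2-(3-hydroxyprop-1-en-2-yl)-5-methyl-4-(tetrahydro-2H-pyran-2-yloxy)phenol (racemic)
Conditions: Bu4NF (2.5 equiv), THF, 0 °C to rt; aq. NH4Cl
Reagents that add atoms: none
Why: Fluoride cleaves both the aryl and the primary alkyl silyl ether (fluoride-mediated desilylation), while the acetal at O3 is inert to fluoride and base.

Step 9
Reactants: 17 2-(3-hydroxyprop-1-en-2-yl)-5-methyl-4-(tetrahydro-2H-pyran-2-yloxy)phenol; 18 isobutyryl chloride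
Product: 19 2-(3-hydroxyprop-1-en-2-yl)-5-methyl-4-(tetrahydro-2H-pyran-2-yloxy)phenyl 2-methylpropanoate (racemic)
Conditions: 18 (1.05 equiv), aq. NaOH (1 M)/CH2Cl2, Bu4NHSO4 (cat.), 0 °C
Reagents that add atoms: none
Why: Under phase-transfer Schotten–Baumann conditions only the phenol is ionized, and its ammonium phenoxide should be acylated in the organic phase far faster than the neutral primary alcohol (chemoselective O-acylation of a phenoxide).

Step 10
Reactants: 19 2-(3-hydroxyprop-1-en-2-yl)-5-methyl-4-(tetrahydro-2H-pyran-2-yloxy)phenyl 2-methylpropanoate; 20 benzoyl chloride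
Product: 21 2-[2-(isobutyryloxy)-4-methyl-5-(tetrahydro-2H-pyran-2-yloxy)phenyl]prop-2-en-1-yl benzoate (racemic)
Conditions: 20, Et3N, DMAP (cat.), CH2Cl2, 0 °C
Reagents that add atoms: none
Why: DMAP-catalysed acylation of the only remaining free hydroxyl, a primary allylic alcohol, with an acid chloride is a standard esterification.

Step 11
Reactants: 21 2-[2-(isobutyryloxy)-4-methyl-5-(tetrahydro-2H-pyran-2-yloxy)phenyl]prop-2-en-1-yl benzoate
Product: 22 2-[5-hydroxy-2-(isobutyryloxy)-4-methylphenyl]prop-2-en-1-yl benzoate (CNP0245407.0)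
Conditions: AcOH/THF/H2O (4:2:1), 40 °C
Reagents that add atoms: none
Why: Aqueous acetic acid hydrolyses the phenolic tetrahydropyranyl acetal (acid-catalysed acetal hydrolysis) and should be too weak to affect the aryl isobutyrate, the allylic benzoate or the 1,1-disubstituted alkene.

**Compound list**

1 | diisopropyl squarate (3,4-diisopropoxycyclobut-3-ene-1,2-dione) | CC(C)OC1=C(OC(C)C)C(=O)C1=O | starting material
2 | 4-hydroxy-2,3-diisopropoxycyclobut-2-en-1-one (racemic) | CC(C)OC1=C(OC(C)C)C(=O)C1O | intermediate
3 | 3-isopropoxycyclobut-3-ene-1,2-dione (isopropyl semisquarate) | CC(C)OC1=CC(=O)C1=O | intermediate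
4 | (E)-1-bromoprop-1-ene | C/C=C/Br | starting material
5 | (E)-prop-1-enyllithium | C/C=C/[Li] | intermediate
6 | 4-hydroxy-3-isopropoxy-4-[(E)-prop-1-enyl]cyclobut-2-en-1-one (racemic) | C/C=C/C1(O)C(=O)C=C1OC(C)C | intermediate
7 | 4-(tert-butyldimethylsilyloxy)-3-isopropoxy-4-[(E)-prop-1-enyl]cyclobut-2-en-1-one (racemic) | C/C=C/C1(O[Si](C)(C)C(C)(C)C)C(=O)C=C1OC(C)C | intermediate
8 | 2-bromoprop-2-en-1-ol | C=C(Br)CO | starting material
9 | [(2-bromoprop-2-en-1-yl)oxy](tert-butyl)dimethylsilane | C=C(Br)CO[Si](C)(C)C(C)(C)C | intermediate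
10 | [3-(tert-butyldimethylsilyloxy)prop-1-en-2-yl]lithium | [Li]C(=C)CO[Si](C)(C)C(C)(C)C | intermediate
11 | lithium 4-(tert-butyldimethylsilyloxy)-1-[3-(tert-butyldimethylsilyloxy)prop-1-en-2-yl]-3-isopropoxy-4-[(E)-prop-1-enyl]cyclobut-2-en-1-olate (racemic, diastereomer mixture) | C/C=C/C1(O[Si](C)(C)C(C)(C)C)C(OC(C)C)=CC1(O[Li])C(=C)CO[Si](C)(C)C(C)(C)C | intermediate
12 | 4-(tert-butyldimethylsilyloxy)-3-[3-(tert-butyldimethylsilyloxy)prop-1-en-2-yl]-4-[(E)-prop-1-enyl]cyclobut-2-en-1-one (racemic) | C/C=C/C1(O[Si](C)(C)C(C)(C)C)C(=O)C=C1C(=C)CO[Si](C)(C)C(C)(C)C | intermediate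
13 | (3Z,5E)-4-(tert-butyldimethylsilyloxy)-3-[3-(tert-butyldimethylsilyloxy)prop-1-en-2-yl]hepta-1,3,5-trien-1-one | C/C=C/C(O[Si](C)(C)C(C)(C)C)=C(\C=C=O)C(=C)CO[Si](C)(C)C(C)(C)C | intermediate
14 | 4-(tert-butyldimethylsilyloxy)-3-[3-(tert-butyldimethylsilyloxy)prop-1-en-2-yl]-6-methylcyclohexa-2,4-dien-1-one (racemic) | CC1C=C(O[Si](C)(C)C(C)(C)C)C(C(=C)CO[Si](C)(C)C(C)(C)C)=CC1=O | intermediate
15 | 4-(tert-butyldimethylsilyloxy)-5-[3-(tert-butyldimethylsilyloxy)prop-1-en-2-yl]-2-methylphenol | C=C(CO[Si](C)(C)C(C)(C)C)c1cc(O)c(C)cc1O[Si](C)(C)C(C)(C)C | intermediate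
16 | 2-{4-(tert-butyldimethylsilyloxy)-5-[3-(tert-butyldimethylsilyloxy)prop-1-en-2-yl]-2-methylphenoxy}tetrahydro-2H-pyran (racemic) | C=C(CO[Si](C)(C)C(C)(C)C)c1cc(OC2CCCCO2)c(C)cc1O[Si](C)(C)C(C)(C)C | intermediate
17 | 2-(3-hydroxyprop-1-en-2-yl)-5-methyl-4-(tetrahydro-2H-pyran-2-yloxy)phenol (racemic) | C=C(CO)c1cc(OC2CCCCO2)c(C)cc1O | intermediate
18 | isobutyryl chloride | CC(C)C(Cl)=O | starting material
19 | 2-(3-hydroxyprop-1-en-2-yl)-5-methyl-4-(tetrahydro-2H-pyran-2-yloxy)phenyl 2-methylpropanoate (racemic) | C=C(CO)c1cc(OC2CCCCO2)c(C)cc1OC(=O)C(C)C | intermediate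
20 | benzoyl chloride | O=C(Cl)c1ccccc1 | starting material
21 | 2-[2-(isobutyryloxy)-4-methyl-5-(tetrahydro-2H-pyran-2-yloxy)phenyl]prop-2-en-1-yl benzoate (racemic) | C=C(COC(=O)c1ccccc1)c1cc(OC2CCCCO2)c(C)cc1OC(=O)C(C)C | intermediate
22 | 2-[5-hydroxy-2-(isobutyryloxy)-4-methylphenyl]prop-2-en-1-yl benzoate (CNP0245407.0) | C=C(COC(=O)c1ccccc1)c1cc(O)c(C)cc1OC(=O)C(C)C | target

**Step count and risks**

Total steps: 11. Longest linear sequence: 10 (steps 1–3 and 5–11; step 4 is a one-step branch).

Steps most likely to fail:

1. Step 5. The silyl group may shift from oxygen to the lithiated carbon before the vinyllithium is trapped, addition next to the quaternary silyloxy carbon may be sluggish, and the primary silyl ether may be lost during the acid-triggered transposition. The fallback sets out from 7 and 8 and returns at 12. Alcohol 8 is treated with three equivalents of t-BuLi in Et2O (−78 to 0 °C) to give lithium 2-lithioprop-2-en-1-olate F1, which carries no silicon that could migrate. F1 adds to 7 to give the dilithium dialkoxide adduct F2. An aqueous NH4Cl quench and catalytic HCl in wet CH2Cl2 should then transpose the carbonyl to 4-(tert-butyldimethylsilyloxy)-3-(3-hydroxyprop-1-en-2-yl)-4-[(E)-prop-1-enyl]cyclobut-2-en-1-one F3. Silylation of the primary alcohol of F3 with TBSCl and imidazole gives 12, so silicon is introduced only after the C–C bond is made.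

2. Step 9. The primary allylic hydroxyl may be acylated competitively, hydroxide may cleave the new aryl ester, or base may transfer the acyl group from the phenolic oxygen to the neighbouring primary hydroxyl. The fallback sets out from 16 and returns at 19, replacing chemoselective acylation by stepwise unmasking. Cs2CO3 in DMF/H2O at rt should cleave only the aryl silyl ether and give 2-[3-(tert-butyldimethylsilyloxy)prop-1-en-2-yl]-5-methyl-4-(tetrahydro-2H-pyran-2-yloxy)phenol F4. Acylation of this single hydroxyl with 18, Et3N and catalytic DMAP gives 2-[3-(tert-butyldimethylsilyloxy)prop-1-en-2-yl]-5-methyl-4-(tetrahydro-2H-pyran-2-yloxy)phenyl 2-methylpropanoate F5. Bu4NF buffered with AcOH in THF then removes the primary silyl ether to give 19.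

3. Step 11. During acetal hydrolysis, acid may add across the electron-rich 1,1-disubstituted alkene with participation of the neighbouring benzoate, or the esters may be partly solvolysed. The fallback sets out from 19 and returns at 22, so that no acid treatment follows installation of the benzoate. The acetal of 19 is hydrolysed first (AcOH/THF/H2O, 40 °C) to 4-hydroxy-2-(3-hydroxyprop-1-en-2-yl)-5-methylphenyl 2-methylpropanoate F6. A Mitsunobu esterification (benzoic acid, PPh3, diisopropyl azodicarboxylate, THF, 0 °C) should then convert only the primary allylic alcohol into the benzoate, because the far more acidic benzoic acid outcompetes the phenol as the nucleophile, and gives 22.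

**Further compounds**

F1 | step 5 | lithium 2-lithioprop-2-en-1-olate | [Li]OCC([Li])=C
F2 | step 5 | dilithium dialkoxide adduct of F1 and 7 (racemic, diastereomer mixture) | C/C=C/C1(O[Si](C)(C)C(C)(C)C)C(OC(C)C)=CC1(O[Li])C(=C)CO[Li]
F3 | step 5 | 4-(tert-butyldimethylsilyloxy)-3-(3-hydroxyprop-1-en-2-yl)-4-[(E)-prop-1-enyl]cyclobut-2-en-1-one (racemic) | C/C=C/C1(O[Si](C)(C)C(C)(C)C)C(=O)C=C1C(=C)CO
F4 | step 9 | 2-[3-(tert-butyldimethylsilyloxy)prop-1-en-2-yl]-5-methyl-4-(tetrahydro-2H-pyran-2-yloxy)phenol (racemic) | C=C(CO[Si](C)(C)C(C)(C)C)c1cc(OC2CCCCO2)c(C)cc1O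
F5 | step 9 | 2-[3-(tert-butyldimethylsilyloxy)prop-1-en-2-yl]-5-methyl-4-(tetrahydro-2H-pyran-2-yloxy)phenyl 2-methylpropanoate (racemic) | C=C(CO[Si](C)(C)C(C)(C)C)c1cc(OC2CCCCO2)c(C)cc1OC(=O)C(C)C
F6 | step 11 | 4-hydroxy-2-(3-hydroxyprop-1-en-2-yl)-5-methylphenyl 2-methylpropanoate | C=C(CO)c1cc(O)c(C)cc1OC(=O)C(C)C
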